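## Retrosynthetic overview
1. Neomacrophorin I comes from a regioselective nucleophilic epoxidation of a quinone monoketal, followed by ketal and acetonide removal. The side chain is (2R,3S)-2,3-dihydroxybutanoate from D-threonine, attached as an acetonide ester.
2. The C11–C12 bond is made by a radical step: the drimanyl-CH2 radical (from the primary iodide) adds to 1,4-benzoquinone. A second radical step installs CH2OH.
3. The trans-decalin, the 8(17)-methylene and C3–O come from one Ti(III) radical bicyclization of a (10S)-epoxy-(E,E)-farnesyl TBS ether. Ring A closes first, then ring B. A ketone/bulky-hydride sequence then inverts 3β-OH to 3α-OH.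
4. The farnesyl chain comes from glycolaldehyde and two isopropenyl units by two Johnson–Claisen cycles plus a Wittig reaction. The quinone ring is pre-formed (benzoquinone) and the epoxide is made last.

**Assumptions**
- The target SMILES has a 3α (axial, 3R) hydroxyl on the normal drimane skeleton (5α-H, 9α-H, 10β-Me), so the Ti(III) product (3β-OH) needs inversion.
- Diazotization of D-threonine proceeds with retention (α-lactone) and gives the (2R,3S) acid.
- Radical hydroxymethylation of a 2-alkylquinone favours C5 (para to the alkyl group). I assume about 3:1, with the 2,6-isomer removed by chromatography.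
- The C12/C13 epoxide diastereomers from the epoxidation are assumed separable.

## Route

**Step 1**
Reactants: 1 D-threonine
Product: 2 (2R,3S)-2,3-dihydroxybutanoic acid
Conditions: NaNO2, 0.5 M aq H2SO4, 0 °C → rt
Reagents that add atoms: water, O
Why: Diazotization of an α-amino acid proceeds through an α-lactone (double inversion), so both stereocentres are retained and the (2R,3S) pattern of the target ester is set here.

**Step 2**
Reactants: 2
Product: 3 (4R,5S)-2,2,5-trimethyl-1,3-dioxolane-4-carboxylic acid
Conditions: 2,2-dimethoxypropane, TsOH (cat.), acetone, rt; then LiOH, THF/H2O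
Reagents that add atoms: 2,2-dimethoxypropane, COC(C)(C)OC
Why: Acetonide formation on the threo diol gives a trans-dioxolane with no new stereocentre. LiOH cleaves any methyl ester formed in situ.

**Step 3**
Reactants: 4 glycolaldehyde dimer (2,5-dihydroxy-1,4-dioxane)
Product: 5 3-methylbut-3-ene-1,2-diol (racemic)
Conditions: isopropenylMgBr (5 equiv), THF, −78 → 0 °C
Reagents that add atoms: isopropenylmagnesium bromide, C=C(C)[Mg]Br
Why: The dimer dissociates to glycolaldehyde and Grignard 1,2-addition gives the allylic diol. The new carbinol stereocentre is irrelevant because it is destroyed in the Claisen step.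

**Step 4**
Reactants: 5
Product: 6 1-(TBSO)-3-methylbut-3-en-2-ol
Conditions: TBSCl, imidazole, CH2Cl2, 0 °C
Reagents that add atoms: TBSCl, CC(C)(C)[Si](C)(C)Cl
Why: The primary hydroxyl is silylated selectively over the secondary allylic one.

**Step 5**
Reactants: 6
Product: 7 methyl (E)-6-(TBSO)-4-methylhex-4-enoate
Conditions: MeC(OMe)3, EtCO2H (cat.), 140 °C, MeOH distilled off
Reagents that add atoms: trimethyl orthoacetate, CC(OC)(OC)OC
Why: Johnson–Claisen [3,3] rearrangement through a chair transition state with CH2OTBS equatorial sets the trisubstituted alkene as E (≥95:5).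

**Step 6**
Reactants: 7
Product: 8 (E)-6-(TBSO)-4-methylhex-4-enal
Conditions: DIBAL-H (1.05 equiv), CH2Cl2, −78 °C
Reagents that add atoms: none
Why: Low-temperature DIBAL stops at the aldehyde; the TBS ether and alkene are untouched.

**Step 7**
Reactants: 8
Product: 9 (E)-1-(TBSO)-3,7-dimethylocta-2,7-dien-6-ol
Conditions: isopropenylMgBr, THF, −78 °C
Reagents that add atoms: isopropenylmagnesium bromide, C=C(C)[Mg]Br
Why: Grignard 1,2-addition gives the secondary allylic alcohol needed for the second Claisen step (new carbinol stereocentre, not retained).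

**Step 8**
Reactants: 9
Product: 10 methyl (4E,8E)-10-(TBSO)-4,8-dimethyldeca-4,8-dienoate
Conditions: MeC(OMe)3, EtCO2H (cat.), 140 °C
Reagents that add atoms: trimethyl orthoacetate, CC(OC)(OC)OC
Why: Second Johnson–Claisen rearrangement; the chair transition state again sets E geometry, giving the (E,E) skipped diene.

**Step 9**
Reactants: 10
Product: 11 (4E,8E)-10-(TBSO)-4,8-dimethyldeca-4,8-dienal
Conditions: DIBAL-H (1.05 equiv), CH2Cl2, −78 °C
Reagents that add atoms: none
Why: Partial ester reduction, as in step 6, with both E-alkenes and the silyl ether intact.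

**Step 10**
Reactants: 11
Product: 12 TBS ether of (2E,6E)-farnesol
Conditions: iPrPPh3Br, KOtBu, THF, 0 °C → rt
Reagents that add atoms: isopropyltriphenylphosphonium bromide (from 2-bromopropane and PPh3), CC(C)[P+](c1ccccc1)(c1ccccc1)c1ccccc1.[Br-]
Why: Wittig olefination with the non-stabilized isopropylidene ylide forms the terminal Me2C=CH– with no stereochemical issue, and the internal E-alkenes are unaffected.

**Step 11**
Reactants: 12
Product: 13 (10S)-10,11-epoxy-(2E,6E)-farnesyl TBS ether
Conditions: Oxone, fructose-derived Shi ketone (30 mol%), K2CO3/EDTA buffer (pH 10.5), Bu4NHSO4, MeCN/DMM, 0 °C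
Reagents that add atoms: Oxone (KHSO5), OOS(=O)(=O)[O-].[K+]
Why: Shi asymmetric epoxidation targets the terminal gem-dimethyl alkene. C2=C3 is deactivated by the allylic silyl ether, and the catalyst enantiomer is chosen to give the (S)-epoxide, which fixes the absolute configuration of the decalin.

**Step 12 (key radical bicyclization)**
Reactants: 13
Product: 14 11-(TBSO)drim-8(17)-en-3β-ol
Conditions: Cp2TiCl2 (20 mol%), Zn, 2,4,6-collidine, TMSCl, THF, rt; then 1 M HCl/THF, 0 °C
Reagents that add atoms: none (TMS ether cleaved on work-up)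
Why: Ti(III) opens the epoxide to the tertiary radical at C4. It closes ring A (6-endo), and the resulting C10 radical closes ring B (6-endo onto C9). Chair–chair transition states from the E,E-alkenes set 5α-H, 10β-Me and 9α-H. C3 keeps the epoxide configuration (3β-OH). Ti–C8 β-hydride elimination gives the exocyclic 8(17)-methylene.

**Step 13**
Reactants: 14
Product: 15 11-(TBSO)drim-8(17)-en-3-one
Conditions: Dess–Martin periodinane, NaHCO3, CH2Cl2, rt
Reagents that add atoms: none
Why: Oxidation of the secondary alcohol to the ketone; the alkene and silyl ether survive.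

**Step 14**
Reactants: 15
Product: 16 11-(TBSO)drim-8(17)-en-3α-ol
Conditions: L-Selectride, THF, −78 °C
Reagents that add atoms: none
Why: The bulky borohydride cannot take the axial trajectory past the 1α/5α diaxial hydrogens, so it attacks equatorially and delivers the axial 3α-OH, the configuration in the target.

**Step 15**
Reactants: 16
Product: 17 drim-8(17)-ene-3α,11-diol
Conditions: TBAF, THF, 0 °C → rt
Reagents that add atoms: none
Why: Fluoride removes the primary silyl ether and leaves the other functional groups unchanged.

**Step 16**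
Reactants: 17
Product: 18 11-iododrim-8(17)-en-3α-ol
Conditions: I2, PPh3, imidazole, CH2Cl2, 0 °C
Reagents that add atoms: iodine, II
Why: Appel iodination is selective for the primary alcohol. The 3α-OH is axial and flanked by the gem-dimethyl group, so it does not react.

**Step 17 (key radical C11–C12 bond formation)**
Reactants: 18; 19 1,4-benzoquinone
Product: 20 2-[(3α-hydroxydrim-8(17)-en-11-yl)]-1,4-benzoquinone
Conditions: BQ (4 equiv), Et3B (1.2 equiv), air, CH2Cl2, 25 °C
Reagents that add atoms: none (BQ is the numbered reactant)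
Why: Proposed new method: Et• (from Et3B/O2) abstracts iodine to give the primary C11 radical. This nucleophilic radical adds to the unsubstituted C=C of BQ (about 10^6–10^7 M⁻¹ s⁻¹), which outcompetes the slow homoallyl 1,2-vinyl shift. The semiquinone adduct is reoxidized by excess BQ to the alkylquinone. The closest known reactions are Et3B-initiated iodine-atom-transfer Giese additions and Jacobsen–Torssell/Minisci alkylation of quinones. No new stereocentre is made and C9 is untouched.

**Step 18**
Reactants: 20; 21 glycolic acid
Product: 22 5-(hydroxymethyl)-2-(drimenylmethyl) quinone, i.e. 2-[(3α-hydroxydrim-8(17)-en-11-yl)]-5-(hydroxymethyl)-1,4-benzoquinone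
Conditions: AgNO3 (30 mol%), (NH4)2S2O8, MeCN/H2O (1:1), 65 °C
Reagents that add atoms: none (glycolic acid is the numbered reactant)
Why: Jacobsen–Torssell decarboxylative generation of •CH2OH. The nucleophilic radical adds at C5, β to the more electrophilic C1 carbonyl and away from the bulky alkyl group. It is faster at the electron-poor quinone than at the exocyclic alkene.

**Step 19**
Reactants: 22; 3
Product: 23 quinone acetonide ester, i.e. the (4R,5S)-dioxolane-4-carboxylate of 22
Conditions: EDC·HCl, DMAP (10 mol%), CH2Cl2, 0 °C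
Reagents that add atoms: none
Why: Steglich esterification of the unhindered primary CH2OH. The axial 3α-OH is too hindered to compete, and the acid α-centre is not epimerized under these mild conditions.

**Step 20**
Reactants: 23
Product: 24 the corresponding hydroquinone (quinone reduced to hydroquinone)
Conditions: Na2S2O4, THF/H2O, rt, 15 min
Reagents that add atoms: none
Why: Reduction of the quinone to the air-sensitive hydroquinone, which is used crude; the ester and acetonide are untouched.

**Step 21**
Reactants: 24
Product: 25 the 4-O-methyl ether, methylated on the OH ortho to CH2O-acyl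
Conditions: TMSCHN2 (1.1 equiv), iPr2NEt, MeOH/MeCN, 0 °C → rt
Reagents that add atoms: trimethylsilyldiazomethane, C[Si](C)(C)C=[N+]=[N-]
Why: The phenol ortho to the acyloxymethyl group is more acidic and less hindered than the one ortho to the decalinylmethyl group, so it is methylated selectively. Alcohols are not methylated under these conditions.

**Step 22**
Reactants: 25
Product: 26 quinone monoketal (C1 ketone, C4 dimethyl ketal)
Conditions: PhI(OAc)2, MeOH, 0 °C, 10 min
Reagents that add atoms: methanol, CO
Why: Oxidation of a 4-methoxyphenol in MeOH places the ketal at the methoxy-bearing carbon (C4) and the carbonyl at C1, next to the alkyl group. This is exactly the pattern needed to direct the next step.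

**Step 23**
Reactants: 26
Product: 27 epoxy-enone ketal
Conditions: t-BuOOH, Triton B (20 mol%), THF, −20 °C
Reagents that add atoms: tert-butyl hydroperoxide, CC(C)(C)OO
Why: Proposed new method: in the monoketal, conjugate addition of t-BuOO⁻ at C3 (a β-monosubstituted, α-alkyl enone) is far faster than at C5 (a β,β-disubstituted enone). Ring closure at C2 then gives the C12/C13 epoxide, with the new cis stereocentres set together by facial selection from the decalin. The closest known reaction is Weitz–Scheffer epoxidation of quinone monoketals.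

**Step 24**
Reactants: 27
Product: 28 neomacrophorin I
Conditions: TFA, H2O, THF (1:2:6), 0 °C → rt
Reagents that add atoms: water, O
Why: Aqueous acid hydrolyzes the dimethyl ketal to the C4 ketone and opens the acetonide to the free (2R,3S)-diol. The epoxyquinone, ester and 3α-OH survive these mild conditions.

## Compound list
1 | D-threonine | C[C@H](O)[C@@H](N)C(=O)O | starting material
2 | (2R,3S)-2,3-dihydroxybutanoic acid | OC(=O)[C@H](O)[C@H](C)O | intermediate
3 | (4R,5S)-2,2,5-trimethyl-1,3-dioxolane-4-carboxylic acid | O=C(O)[C@@H]1OC(C)(C)O[C@H]1C | intermediate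
4 | glycolaldehyde dimer | OC1COC(O)CO1 | starting material
5 | 3-methylbut-3-ene-1,2-diol | C=C(C)C(O)CO | intermediate
6 | 1-(TBSO)-3-methylbut-3-en-2-ol | C=C(C)C(O)CO[Si](C)(C)C(C)(C)C | intermediate
7 | methyl (E)-6-(TBSO)-4-methylhex-4-enoate | COC(=O)CC/C(C)=C/CO[Si](C)(C)C(C)(C)C | intermediate
8 | (E)-6-(TBSO)-4-methylhex-4-enal | O=CCC/C(C)=C/CO[Si](C)(C)C(C)(C)C | intermediate
9 | (E)-1-(TBSO)-3,7-dimethylocta-2,7-dien-6-ol | C=C(C)C(O)CC/C(C)=C/CO[Si](C)(C)C(C)(C)C | intermediate
10 | methyl (4E,8E)-10-(TBSO)-4,8-dimethyldeca-4,8-dienoate | COC(=O)CC/C(C)=C/CC/C(C)=C/CO[Si](C)(C)C(C)(C)C | intermediate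
11 | (4E,8E)-10-(TBSO)-4,8-dimethyldeca-4,8-dienal | O=CCC/C(C)=C/CC/C(C)=C/CO[Si](C)(C)C(C)(C)C | intermediate
12 | (2E,6E)-farnesyl TBS ether | CC(C)=CCC/C(C)=C/CC/C(C)=C/CO[Si](C)(C)C(C)(C)C | intermediate
13 | (10S)-10,11-epoxyfarnesyl TBS ether | CC1(C)O[C@H]1CC/C(C)=C/CC/C(C)=C/CO[Si](C)(C)C(C)(C)C | intermediate
14 | 11-(TBSO)drim-8(17)-en-3β-ol | C=C1CC[C@H]2C(C)(C)[C@@H](O)CC[C@]2(C)[C@H]1CO[Si](C)(C)C(C)(C)C | intermediate
15 | 11-(TBSO)drim-8(17)-en-3-one | C=C1CC[C@H]2C(C)(C)C(=O)CC[C@]2(C)[C@H]1CO[Si](C)(C)C(C)(C)C | intermediate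
16 | 11-(TBSO)drim-8(17)-en-3α-ol | C=C1CC[C@H]2C(C)(C)[C@H](O)CC[C@]2(C)[C@H]1CO[Si](C)(C)C(C)(C)C | intermediate
17 | drim-8(17)-ene-3α,11-diol | C=C1CC[C@H]2C(C)(C)[C@H](O)CC[C@]2(C)[C@H]1CO | intermediate
18 | 11-iododrim-8(17)-en-3α-ol | C=C1CC[C@H]2C(C)(C)[C@H](O)CC[C@]2(C)[C@H]1CI | intermediate
19 | 1,4-benzoquinone | O=C1C=CC(=O)C=C1 | starting material
20 | 2-(3α-hydroxydrim-8(17)-en-11-yl)-1,4-benzoquinone | C=C1CC[C@H]2C(C)(C)[C@H](O)CC[C@]2(C)[C@H]1CC1=CC(=O)C=CC1=O | intermediate
21 | glycolic acid | OCC(=O)O | starting material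
22 | 5-(hydroxymethyl) derivative of 20 | C=C1CC[C@H]2C(C)(C)[C@H](O)CC[C@]2(C)[C@H]1CC1=CC(=O)C(CO)=CC1=O | intermediate
23 | acetonide ester of 22 | C=C1CC[C@H]2C(C)(C)[C@H](O)CC[C@]2(C)[C@H]1CC1=CC(=O)C(COC(=O)[C@@H]3OC(C)(C)O[C@H]3C)=CC1=O | intermediate
24 | hydroquinone of 23 | C=C1CC[C@H]2C(C)(C)[C@H](O)CC[C@]2(C)[C@H]1Cc1cc(O)c(COC(=O)[C@@H]3OC(C)(C)O[C@H]3C)cc1O | intermediate
25 | 4-O-methyl ether of 24 | C=C1CC[C@H]2C(C)(C)[C@H](O)CC[C@]2(C)[C@H]1Cc1cc(OC)c(COC(=O)[C@@H]3OC(C)(C)O[C@H]3C)cc1O | intermediate
26 | quinone monoketal | C=C1CC[C@H]2C(C)(C)[C@H](O)CC[C@]2(C)[C@H]1CC1=CC(OC)(OC)C(COC(=O)[C@@H]3OC(C)(C)O[C@H]3C)=CC1=O | intermediate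
27 | epoxy-enone ketal | C=C1CC[C@H]2C(C)(C)[C@H](O)CC[C@]2(C)[C@H]1C[C@]12O[C@H]1C(OC)(OC)C(COC(=O)[C@@H]3OC(C)(C)O[C@H]3C)=CC2=O | intermediate
28 | neomacrophorin I | C=C1CC[C@H]2C(C)(C)[C@H](O)CC[C@]2(C)[C@H]1C[C@]12O[C@H]1C(=O)C(COC(=O)[C@H](O)[C@H](C)O)=CC2=O | target

**Total step count:** 24 (including the 2-step side-chain branch).
**Longest linear sequence:** 22 steps (steps 3–24).

## Three steps most likely to fail
1. **Step 17 (radical alkylation of BQ).** Risks are low yield and the homoallyl 1,2-vinyl shift of the neopentyl-type C11 radical. Fallback: attach the arene before cyclization. Couple 2,5-bis(chloromethyl)-1,4-dimethoxybenzene, desymmetrized, with an (E)-alkenyl nucleophile to make an aryl-farnesyl epoxide. Run the Ti(III) cascade on that, then oxidize the arene to the quinone.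
2. **Step 18 (C5 vs C6 hydroxymethylation).** Regioselectivity may be poor. Fallback: use ionic boron-mediated ortho-hydroxymethylation (paraformaldehyde/PhB(OH)2) on the 2-alkylhydroquinone, which is directed by the less hindered phenol, and then oxidize back to the quinone.
3. **Step 23 (epoxidation regiochemistry and dr).** The monoketal should direct attack to C3, but facial selectivity relative to the remote C9 centre is uncertain. Fallback: mask the C5=C6 alkene of 2-alkylbenzoquinone (20) as its cyclopentadiene Diels–Alder adduct. Epoxidize C2=C3, perform retro-Diels–Alder, and add the CH2OR′ group last. Alternatively, use a chiral cinchona phase-transfer peroxide epoxidation to override substrate bias.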